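## Structural features

The target 30 is a daucane sesquiterpenoid ester: a trans-fused bicyclo[5.3.0]decane in which cyclopentane ring A (C1–C5) and cycloheptane ring B (C1, C5–C10) share the C1–C5 bond. Daucane locants are used for all bicyclic compounds (C14 is the methylene carbon on C8), and β means the face that carries the C1 methyl group. There are five stereocentres, (1R,4R,5S,6S,9S). The quaternary C1 (methyl β), the ring-fusion C5 (H α), the fully substituted carbinol C4 (OH β, isopropyl α) and the ester carbinol C6 (vanillate α) stand in a row; C9 (OH α) sits alone across ring B, next to the C8 exocyclic methylene. The fragile elements are the tertiary C4 alcohol 1,3 to the C6 oxygen (dehydration, and retro-aldol cleavage of any β-hydroxy ketone on the way), the allylic alcohol with its 1,1-disubstituted alkene, and the aryl ester with a free phenol. The real difficulty is the C1/C5/C4/C6 array: a quaternary carbon without a heteroatom must be set in absolute terms, and the C5 hydrogen must end up trans to the C1 methyl and the C4 hydroxyl but cis to the C6 oxygen. Ring B needs oxygen at C6 and C9 and one extra carbon on C8, which makes ketones at C6 and C9 the natural handles. The key step uses the fact that C1 and C5 are the β- and α-carbons of a C6 carbonyl, while C2–C3–C4 is a three-carbon chain whose end C4 carries the isopropyl group and is bonded to C5; this is the pattern a 1-isopropyl allenylsilane lays across the C1=C5 bond of a ring B enone. Because C9 must pass through a ketone later, its configuration in the enone is free and can serve as a temporary control element for C1.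

## Logic of the disconnections

30 ⇒ 29. The aryl O–Si bond is restored. The phenol is kept masked to the end because a free guaiacol-type phenol would interfere with the acylation, the formaldehyde condensation and the borane. The forward step must cleave an aryl silyl ether without touching the C6 ester, the tertiary alcohol or the allylic alcohol.

29 ⇒ 28. The C9–H bond is cut, which turns the allylic carbinol into an enone carbonyl. C9 is remote from the other stereocentres, so reagent control is the direct way to set it, and the ketone is also what activates C8. The forward step must deliver hydride 1,2 and to the β face.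

28 ⇒ 25 + 26. The C8=C14 bond is cut. C14 becomes a one-carbon electrophile and ring B simplifies to a plain C9 ketone. The forward step must condense at C8 and not at C10, and must not move the new alkene into the ring.

25 ⇒ 21 + 24, and 24 ⇒ 22. The C6–O acyl bond is cut, so the arene arrives late and convergently. The forward step must acylate the secondary C6 hydroxyl in the presence of the tertiary C4 hydroxyl, which is why the phenol of 22 is silylated first.

21 ⇒ 20. The C6–H bond is cut. With a ketone at C6 the C4 hydroxyl can deliver hydride internally and fix the 4β/6α relationship. The forward step must leave the second ketone at C9 alone.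

20 ⇒ 19. The C5–H bond is cut and the C5–O bond restored: a β-hydroxy ketone is traced back to an α,β-epoxy ketone. The epoxide carries the C4 oxygen with defined configuration, and reductive cleavage breaks only the C–O bond next to the carbonyl. The forward step must protonate C5 on the α face.

19 ⇒ 18 ⇒ 17 ⇒ 16. The C4–O and C5–O bonds are cut back to the C4=C5 alkene of a conjugated enone. The C6 carbinol needed to steer the oxygen comes from the C6 ketone, and both carbinols of 18 are oxidised together. Three stereocentres disappear and only C1 and C9 remain. The forward steps must add hydride to the α face of C6 and then deliver oxygen syn to the new hydroxyl.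

16 ⇒ 15 ⇒ 14. The C3–Si and O–Si bonds are restored and the alkene is moved from C4=C5 back to C3=C4. This gives the direct annulation product. One acid treatment in the forward direction must remove both silyl groups and bring the alkene into conjugation.

14 ⇒ 9 + 13. The C1–C2 and C4–C5 bonds are cut, ring A falls away, and a bicycle with two stereocentres becomes a monocyclic enone and a six-carbon allene. The forward step must form C1–C2 anti to the C9 silyloxy group and close the ring before silicon is lost.

9 ⇒ 8. The C1=C5 bond is cut. The seven-membered ring opens to an acyclic dienone with one stereocentre. The forward step is a ring-closing metathesis that must form a trisubstituted enone.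

8 ⇒ 6 + 7. The C5–C6 bond is cut between the vinyl group and an acyl donor. The forward step must stop at the ketone.

6 ⇒ 5 ⇒ 4 ⇒ 3 ⇒ 1 + 2. The O–Si bond, the amide C–N bond (as a lactone opening) and the C9–C10 bond are cut. The γ-hydroxy ester 3 would lactonise in any case, so 4 is made on purpose and opened with the amine, and silylation follows the opening. The forward allylation must set the C9 carbinol in absolute terms.

13 ⇒ 11 + 12, and 11 ⇒ 10. The bond between C4 and the isopropyl carbon is cut in the SN2′ sense. The forward step must attack the silyl-bearing alkyne carbon and not the CH2 carbon.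

## Other disconnections considered

Alternative 1: The cut removes C1–C10 and C4–C5 at once and leads to acyclic farnesyl diphosphate A1. In the forward direction a daucane-forming sesquiterpene cyclase would ionise A1, close both rings in one cationic cascade, shift hydride to the isopropyl cation and lose the C5 proton to give dauca-4,8-diene A2 with C1 fixed by the enzyme.
- In its favour: the whole C15 skeleton, including C14, would come from a fermentable precursor in one step with catalyst control of C1. On skeleton-building step count it is better than the chosen plan, which needs eight steps to reach 14 and adds C14 separately.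
- Also in its favour: the C8=C9 alkene with its methyl group is the right substrate for an ene-type photooxygenation to the 8(14)-en-9-ol. That would be at least the equal of the ketone, methylenation and reduction sequence used here.
- Against it: A2 has no oxygen at all. The C4 hydration with C5–H trans and the C6 oxygenation would have to be done on a hydrocarbon with two alkenes and many allylic positions. The C6 carbonyl that organises this chemistry in 16 (directed epoxidation, reductive opening, directed reduction) is absent.
- Comparison: mechanistically the cyclisation is fully enzyme-controlled while everything after it is substrate-controlled; in the chosen plan it is the other way round for ring A. It also needs a cyclase of the right absolute sense and a biotransformation set-up. Overall it is shorter to the skeleton but less certain from the skeleton to 30.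

Alternative 2: The cut removes C7–C8 and C1–C10 and leads to the silyloxydiene A3 and the vinyldiazoacetate A4. In the forward direction a chiral dirhodium tetracarboxylate, Rh2(O2CR*)4, would form the carbenoid of A4, cyclopropanate the terminal alkene of A3 and the cis-divinylcyclopropane would undergo Cope rearrangement to the bicycle A5.
- In its favour: C1 would be set by the catalyst, with no stereogenic helper group to install and erase. On this point it is better than substrate control through C9.
- Also in its favour: A5 carries oxygen at C6 and C9, the future C14 as the ester on C8 and a carbonyl at C4, so it maps onto ring B better than 14 does.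
- Against it: the Cope step must create the quaternary centre from a fully substituted cyclopentene carbon, and A3 is an acid-sensitive diene. A5 also holds three carbonyl-level groups plus an ester that must be told apart.
- Further against it: the isopropyl group would have to be added to a hindered, enolisable C4 ketone with facial control, and C5 would still have to be set trans, now between two carbonyl groups. 14 already carries the isopropyl group.
- Comparison: the mechanism is pericyclic and stereospecific where the chosen step is stepwise and cationic. The step count to the bicycle is about equal, but functional-group differentiation afterwards is heavier.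

Alternative 3: The cut removes only C1–C5 and leads to the ten-membered enedione A6, drawn here as the E isomer. In the forward direction a base would form the C5 enolate of the C6 ketone, which adds across the ring to C1 of the C9 enone and gives the trans-fused dione A7.
- In its favour: one bond closes both rings and sets C1 and C5 relative to a C4 centre that already carries its oxygen and isopropyl group. If the transannular transition state behaves, this answers the C5 problem more directly than the redox sequence of steps 10–13, and on that point it is better.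
- Equal on the endgame: A7 is the triethylsilyl ether of 20, so the two plans would share steps 14–19.
- Against it: A6 needs an enantioselective construction of an acyclic tertiary carbinol and a medium-ring closure. The C5 enolate is β to the C4 silyloxy group, so elimination competes with the Michael addition, and enolisation at C7, C8 or C10 is also possible.
- Comparison: the facial outcome depends on the conformation of a ten-membered ring and cannot be argued from a simple model, whereas the chosen plan sets C4 by a directed, predictable step. The key step builds more complexity, but the precursor is likely to cost more steps than 9 and 13 together.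

Key step: step 8

## Steps

Step 1
Reactants: 1 methyl 4-oxobutanoate; 2 (2-methylallyl)magnesium chloride
Product: 4 (S)-5-(2-methylallyl)dihydrofuran-2(3H)-one, via hydroxy ester 3 (not isolated)
Conditions: 2, (+)-Ipc2BOMe, Et2O, −78 °C → rt; then 1, −78 °C; H2O2, pH 7 buffer, MeOH, rt; p-TsOH·H2O (cat.), CH2Cl2, rt
Reagents that add atoms: none
Why: Brown-type asymmetric allylboration: the B-(2-methylallyl)diisopinocampheylborane formed in the flask adds through a closed chair transition state, and the reagent from (+)-Ipc2BOMe (derived from (−)-α-pinene) should attack the Re face of this α-unbranched aldehyde and set the (S)-carbinol that becomes C9; acid then closes the γ-hydroxy ester to the lactone, which protects the alcohol and activates the acyl group.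

Step 2
Reactants: 4 (S)-5-(2-methylallyl)dihydrofuran-2(3H)-one
Product: 5 (S)-4-hydroxy-N-methoxy-N,6-dimethylhept-6-enamide
Conditions: MeNHOMe·HCl, AlMe3, CH2Cl2, 0 °C → rt
Reagents that add atoms: N,O-dimethylhydroxylamine hydrochloride, CNOC.Cl
Why: Weinreb aminolysis of a lactone by the aluminium amide made from AlMe3 and the amine salt; the stereocentre is not touched, and the crude γ-hydroxy amide is silylated at once because it can close back to 4.

Step 3
Reactants: 5 (S)-4-hydroxy-N-methoxy-N,6-dimethylhept-6-enamide
Product: 6 (S)-4-(tert-butyldimethylsilyloxy)-N-methoxy-N,6-dimethylhept-6-enamide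
Conditions: TBSCl, imidazole, DMF, rt
Reagents that add atoms: tert-butyldimethylsilyl chloride, CC(C)(C)[Si](C)(C)Cl
Why: Standard silylation of a secondary alcohol; the silyl ether blocks relactonisation, should survive TiCl4 at −78 °C and later shields one face of the enone.

Step 4
Reactants: 6 (S)-4-(tert-butyldimethylsilyloxy)-N-methoxy-N,6-dimethylhept-6-enamide; 7 vinylmagnesium bromide
Product: 8 (S)-6-(tert-butyldimethylsilyloxy)-8-methylnona-1,8-dien-3-one
Conditions: 7, THF, 0 °C; inverse quench into cold 1 M HCl
Reagents that add atoms: none
Why: Weinreb ketone synthesis: the chelated tetrahedral adduct stops at the ketone stage, and the cold acidic inverse quench keeps the liberated amine from adding to the vinyl ketone.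

Step 5
Reactants: 8 (S)-6-(tert-butyldimethylsilyloxy)-8-methylnona-1,8-dien-3-one
Product: 9 (S)-5-(tert-butyldimethylsilyloxy)-3-methylcyclohept-2-en-1-one
Conditions: second-generation Grubbs catalyst (H2IMes)(PCy3)Cl2Ru=CHPh (5 mol %), CH2Cl2 (5 mM), 40 °C
Reagents that add atoms: none
Why: Ring-closing metathesis between the vinyl ketone and the 1,1-disubstituted alkene with loss of ethene forms the seven-membered ring and the trisubstituted enone in one step; high dilution disfavours dimerisation and the stereocentre is untouched.

Step 6
Reactants: 10 3-(trimethylsilyl)prop-2-yn-1-ol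
Product: 11 3-(trimethylsilyl)prop-2-yn-1-yl methanesulfonate
Conditions: MsCl, Et3N, CH2Cl2, −20 °C
Reagents that add atoms: methanesulfonyl chloride, CS(=O)(=O)Cl
Why: Sulfonylation of a primary propargylic alcohol under standard conditions; the mesylate is used crude because it is reactive.

Step 7
Reactants: 11 3-(trimethylsilyl)prop-2-yn-1-yl methanesulfonate; 12 isopropylmagnesium chloride
Product: 13 trimethyl(4-methylpenta-1,2-dien-3-yl)silane
Conditions: 12, CuBr, LiBr, THF, −78 °C → rt
Reagents that add atoms: none
Why: SN2′ displacement of the propargylic mesylate by the organocopper reagent made from 12 and CuBr·LiBr: attack at the silyl-bearing alkyne carbon gives the 1-isopropyl-1-(trimethylsilyl)allene, the established way to 1-alkyl-1-silylallenes.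

Step 8
Reactants: 9 (S)-5-(tert-butyldimethylsilyloxy)-3-methylcyclohept-2-en-1-one; 13 trimethyl(4-methylpenta-1,2-dien-3-yl)silane
Product: 14 cis-fused 9β-(tert-butyldimethylsilyloxy)-4-isopropyl-1β-methyl-3-(trimethylsilyl)bicyclo[5.3.0]dec-3-en-6-one (5β-H)
Conditions: TiCl4 (1.2 equiv), 13 (1.5 equiv), CH2Cl2, −78 °C; aq. NaHCO3
Reagents that add atoms: none
Why: TiCl4 binds the enone carbonyl and the CH2 terminus of the allene adds to the β-carbon C1 (C1–C2 bond), which gives a titanium enolate and a vinyl cation stabilised by the neighbouring C–Si bond. A 1,2-shift of silicon moves the positive charge to the isopropyl-bearing carbon, and the enolate carbon C5 captures it (C4–C5 bond). The closest known reaction type is the Danheiser (trimethylsilyl)cyclopentene annulation of enones, a relative of the Sakurai allylation. Ring A closes in the second bond-forming event, a cation–enolate collapse of the 5-(enolexo)-endo-dig type in which the former allene carbons become C2, C3 and C4. C1 is set by the face of the conjugate addition: the allene should approach trans to the C9 silyloxy group, the 1,3-related substituent that shields one face of the cycloheptenone as it does in additions to 5-substituted cycloalkenones. C5 is set by the tether, because the three-carbon chain can reach the enolate only on the face it already occupies, hence the cis fusion, which does not matter since C5 is levelled in step 9. The step needs the right regiochemistry, secured because only attack through the CH2 terminus gives a silicon-stabilised cation, and it needs ring closure to outrun chloride-induced loss of silicon, which the substituent on the silyl-bearing allene carbon and the low temperature favour. It also needs facial selectivity, for which the only element in the substrate is the C9 silyl ether.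

Step 9
Reactants: 14 cis-fused 9β-(tert-butyldimethylsilyloxy)-4-isopropyl-1β-methyl-3-(trimethylsilyl)bicyclo[5.3.0]dec-3-en-6-one (5β-H)
Product: 16 9β-hydroxy-4-isopropyl-1β-methylbicyclo[5.3.0]dec-4-en-6-one, via hydroxy vinylsilane 15 (not isolated)
Conditions: p-TsOH·H2O, MeCN–H2O, rt → 70 °C
Reagents that add atoms: none
Why: Aqueous acid first cleaves the secondary silyl ether; on warming the vinylsilane is protonated at C3 to a β-silyl cation at C4 that loses silicon (ipso protodesilylation), and acid-catalysed enolisation moves the alkene into conjugation as the tetrasubstituted enone, the thermodynamic isomer, which erases the cis ring fusion at C5.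

Step 10
Reactants: 16 9β-hydroxy-4-isopropyl-1β-methylbicyclo[5.3.0]dec-4-en-6-one
Product: 17 4-isopropyl-1β-methylbicyclo[5.3.0]dec-4-ene-6β,9β-diol
Conditions: NaBH4, CeCl3·7H2O, MeOH, −40 °C
Reagents that add atoms: none
Why: Luche 1,2-reduction; hydride should add to the α face of C6, opposite the angular methyl on the neighbouring C1, giving the 6β-alcohol that is needed to steer the epoxidation.

Step 11
Reactants: 17 4-isopropyl-1β-methylbicyclo[5.3.0]dec-4-ene-6β,9β-diol
Product: 18 4β,5β-epoxy-4α-isopropyl-1β-methylbicyclo[5.3.0]decane-6β,9β-diol
Conditions: VO(acac)2 (5 mol %), t-BuOOH, CH2Cl2, 0 °C → rt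
Reagents that add atoms: tert-butyl hydroperoxide, CC(C)(C)OO
Why: Hydroxyl-directed epoxidation of an allylic alcohol: the vanadium alkylperoxide bound to the 6β-oxygen delivers oxygen to the same face of the electron-rich tetrasubstituted alkene, which sets C4 (C–O β, isopropyl α); the remote 9β-hydroxyl lies on the same face and cannot oppose it.

Step 12
Reactants: 18 4β,5β-epoxy-4α-isopropyl-1β-methylbicyclo[5.3.0]decane-6β,9β-diol
Product: 19 4β,5β-epoxy-4α-isopropyl-1β-methylbicyclo[5.3.0]decane-6,9-dione
Conditions: Dess–Martin periodinane (2.5 equiv), NaHCO3, CH2Cl2, rt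
Reagents that add atoms: none
Why: Dess–Martin oxidation of both secondary alcohols; the bicarbonate buffer protects the tetrasubstituted epoxide, and the C9 stereocentre, whose only task was to control step 8, disappears.

Step 13
Reactants: 19 4β,5β-epoxy-4α-isopropyl-1β-methylbicyclo[5.3.0]decane-6,9-dione
Product: 20 trans-fused 4β-hydroxy-4α-isopropyl-1β-methylbicyclo[5.3.0]decane-6,9-dione (5α-H)
Conditions: SmI2 (2.5 equiv), THF–MeOH, −90 °C
Reagents that add atoms: none
Why: Reductive cleavage of an α,β-epoxy ketone by SmI2: two electrons break only the C5–O bond, so the C4–O bond keeps its β configuration; the trivalent samarium enolate should be protonated at C5 on the α face, away from the angular methyl and the samarium-bound C4 alkoxide and towards the ring fusion that keeps C6 anti to the isopropyl group; the isolated C9 ketone should not be reduced at −90 °C.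

Step 14
Reactants: 20 trans-fused 4β-hydroxy-4α-isopropyl-1β-methylbicyclo[5.3.0]decane-6,9-dione (5α-H)
Product: 21 trans-fused 4β,6α-dihydroxy-4α-isopropyl-1β-methylbicyclo[5.3.0]decan-9-one (5α-H)
Conditions: Me4NBH(OAc)3, MeCN–AcOH, −30 °C
Reagents that add atoms: none
Why: Saksena–Evans reduction: the tertiary C4 hydroxyl exchanges onto boron and delivers hydride internally to the β face of the C6 carbonyl, giving the 6α-alcohol (anti 1,3-diol); the C9 ketone has no β-hydroxyl and should not be reduced by this mild reagent.

Step 15
Reactants: 22 vanillic acid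
Product: 24 4-(tert-butyldimethylsilyloxy)-3-methoxybenzoic acid, via silyl ester 23 (not isolated)
Conditions: TBSCl (2.5 equiv), imidazole, DMF, rt; AcOH–THF–H2O, rt
Reagents that add atoms: tert-butyldimethylsilyl chloride, CC(C)(C)[Si](C)(C)Cl
Why: Silylation of phenol and acid followed by selective hydrolysis of the labile silyl ester leaves the aryl silyl ether, which should be stable to the carbodiimide, the methylenation and the borane and is cleaved by fluoride at the end.

Step 16
Reactants: 21 trans-fused 4β,6α-dihydroxy-4α-isopropyl-1β-methylbicyclo[5.3.0]decan-9-one (5α-H); 24 4-(tert-butyldimethylsilyloxy)-3-methoxybenzoic acid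
Product: 25 trans-fused 4β-hydroxy-4α-isopropyl-1β-methyl-9-oxobicyclo[5.3.0]dec-6α-yl 4-(tert-butyldimethylsilyloxy)-3-methoxybenzoate
Conditions: EDC·HCl, DMAP (4-dimethylaminopyridine), CH2Cl2, rt
Reagents that add atoms: none
Why: Steglich esterification: only the secondary 6α-hydroxyl is acylated, the tertiary C4 hydroxyl is too hindered, and no stereocentre is touched.

Step 17
Reactants: 25 trans-fused 4β-hydroxy-4α-isopropyl-1β-methyl-9-oxobicyclo[5.3.0]dec-6α-yl 4-(tert-butyldimethylsilyloxy)-3-methoxybenzoate; 26 formaldehyde (as paraformaldehyde)
Product: 28 trans-fused 4β-hydroxy-4α-isopropyl-1β-methyl-8-methylene-9-oxobicyclo[5.3.0]dec-6α-yl 4-(tert-butyldimethylsilyloxy)-3-methoxybenzoate, via Mannich base 27 (not isolated)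
Conditions: 26, i-Pr2NH·CF3CO2H, CF3CO2H (cat.), THF, reflux
Reagents that add atoms: none
Why: α-Methylenation by Mannich condensation with formaldehyde and β-elimination of the amine; enolisation towards C8 is favoured because C10 is neopentylic next to the quaternary C1, and the new carbon is C14 of the target.

Step 18
Reactants: 28 trans-fused 4β-hydroxy-4α-isopropyl-1β-methyl-8-methylene-9-oxobicyclo[5.3.0]dec-6α-yl 4-(tert-butyldimethylsilyloxy)-3-methoxybenzoate
Product: 29 trans-fused 4β,9α-dihydroxy-4α-isopropyl-1β-methyl-8-methylenebicyclo[5.3.0]dec-6α-yl 4-(tert-butyldimethylsilyloxy)-3-methoxybenzoate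
Conditions: (R)-2-methyl-CBS-oxazaborolidine ((R)-1-methyl-3,3-diphenyltetrahydro-1H,3H-pyrrolo[1,2-c][1,3,2]oxazaborole, 0.5 equiv), catecholborane, toluene, −78 °C
Reagents that add atoms: none
Why: Corey–Bakshi–Shibata reduction: with the (R)-catalyst and the α-methylene carbon C8 as the larger group, hydride should be delivered to the β face of C9, giving the (9S)-allylic alcohol (OH α); catecholborane at low temperature reduces 1,2 and should not hydroborate the alkene.

Step 19
Reactants: 29 trans-fused 4β,9α-dihydroxy-4α-isopropyl-1β-methyl-8-methylenebicyclo[5.3.0]dec-6α-yl 4-(tert-butyldimethylsilyloxy)-3-methoxybenzoate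
Product: 30 (1R,4R,5S,6S,9S)-4,9-dihydroxy-4-isopropyl-1-methyl-8-methylenebicyclo[5.3.0]dec-6-yl 4-hydroxy-3-methoxybenzoate (CNP0330487.1)
Conditions: Bu4NF, AcOH, THF, 0 °C
Reagents that add atoms: none
Why: Fluoride cleaves the aryl silyl ether selectively; acetic acid buffers the phenoxide so that the C6 ester should neither migrate nor cleave.

## Compound list

1 | methyl 4-oxobutanoate | COC(=O)CCC=O | starting material
2 | (2-methylallyl)magnesium chloride | C=C(C)C[Mg]Cl | starting material
3 | methyl (S)-4-hydroxy-6-methylhept-6-enoate | C=C(C)C[C@@H](O)CCC(=O)OC | intermediate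
4 | (S)-5-(2-methylallyl)dihydrofuran-2(3H)-one | C=C(C)C[C@@H]1CCC(=O)O1 | intermediate
5 | (S)-4-hydroxy-N-methoxy-N,6-dimethylhept-6-enamide | C=C(C)C[C@@H](O)CCC(=O)N(C)OC | intermediate
6 | (S)-4-(tert-butyldimethylsilyloxy)-N-methoxy-N,6-dimethylhept-6-enamide | C=C(C)C[C@@H](O[Si](C)(C)C(C)(C)C)CCC(=O)N(C)OC | intermediate
7 | vinylmagnesium bromide | C=C[Mg]Br | starting material
8 | (S)-6-(tert-butyldimethylsilyloxy)-8-methylnona-1,8-dien-3-one | C=C(C)C[C@@H](O[Si](C)(C)C(C)(C)C)CCC(=O)C=C | intermediate
9 | (S)-5-(tert-butyldimethylsilyloxy)-3-methylcyclohept-2-en-1-one | O=C1C=C(C)C[C@@H](O[Si](C)(C)C(C)(C)C)CC1 | intermediate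
10 | 3-(trimethylsilyl)prop-2-yn-1-ol | C[Si](C)(C)C#CCO | starting material
11 | 3-(trimethylsilyl)prop-2-yn-1-yl methanesulfonate | C[Si](C)(C)C#CCOS(C)(=O)=O | intermediate
12 | isopropylmagnesium chloride | CC(C)[Mg]Cl | starting material
13 | trimethyl(4-methylpenta-1,2-dien-3-yl)silane, the 1-isopropyl-1-(trimethylsilyl)allene | C=C=C(C(C)C)[Si](C)(C)C | intermediate
14 | cis-fused 9β-(tert-butyldimethylsilyloxy)-4-isopropyl-1β-methyl-3-(trimethylsilyl)bicyclo[5.3.0]dec-3-en-6-one (5β-H) | C1CC(=O)[C@H]2[C@](C)(CC([Si](C)(C)C)=C2C(C)C)C[C@H]1O[Si](C)(C)C(C)(C)C | intermediate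
15 | cis-fused 9β-hydroxy-4-isopropyl-1β-methyl-3-(trimethylsilyl)bicyclo[5.3.0]dec-3-en-6-one (5β-H) | C1CC(=O)[C@H]2[C@](C)(CC([Si](C)(C)C)=C2C(C)C)C[C@H]1O | intermediate
16 | 9β-hydroxy-4-isopropyl-1β-methylbicyclo[5.3.0]dec-4-en-6-one | C1CC(=O)C2=C(C(C)C)CC[C@]2(C)C[C@H]1O | intermediate
17 | 4-isopropyl-1β-methylbicyclo[5.3.0]dec-4-ene-6β,9β-diol | C1C[C@@H](O)C2=C(C(C)C)CC[C@]2(C)C[C@H]1O | intermediate
18 | 4β,5β-epoxy-4α-isopropyl-1β-methylbicyclo[5.3.0]decane-6β,9β-diol | C1C[C@@H](O)[C@@]23O[C@@]3(C(C)C)CC[C@]2(C)C[C@H]1O | intermediate
19 | 4β,5β-epoxy-4α-isopropyl-1β-methylbicyclo[5.3.0]decane-6,9-dione | C1CC(=O)[C@@]23O[C@@]3(C(C)C)CC[C@]2(C)CC1=O | intermediate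
20 | trans-fused 4β-hydroxy-4α-isopropyl-1β-methylbicyclo[5.3.0]decane-6,9-dione (5α-H) | O=C1CCC(=O)[C@@H]2[C@](C)(CC[C@@]2(O)C(C)C)C1 | intermediate
21 | trans-fused 4β,6α-dihydroxy-4α-isopropyl-1β-methylbicyclo[5.3.0]decan-9-one (5α-H) | O=C1CC[C@H](O)[C@@H]2[C@](C)(CC[C@@]2(O)C(C)C)C1 | intermediate
22 | vanillic acid | COc1cc(C(=O)O)ccc1O | starting material
23 | tert-butyldimethylsilyl 4-(tert-butyldimethylsilyloxy)-3-methoxybenzoate | COc1cc(C(=O)O[Si](C)(C)C(C)(C)C)ccc1O[Si](C)(C)C(C)(C)C | intermediate
24 | 4-(tert-butyldimethylsilyloxy)-3-methoxybenzoic acid | COc1cc(C(=O)O)ccc1O[Si](C)(C)C(C)(C)C | intermediate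
25 | trans-fused 4β-hydroxy-4α-isopropyl-1β-methyl-9-oxobicyclo[5.3.0]dec-6α-yl 4-(tert-butyldimethylsilyloxy)-3-methoxybenzoate | O=C1CC[C@H](OC(=O)c2ccc(O[Si](C)(C)C(C)(C)C)c(OC)c2)[C@@H]2[C@](C)(CC[C@@]2(O)C(C)C)C1 | intermediate
26 | formaldehyde (used as paraformaldehyde) | C=O | starting material
27 | 8-[(diisopropylamino)methyl] derivative of 25 (both C8 epimers) | CC(C)N(CC1C[C@H](OC(=O)c2ccc(O[Si](C)(C)C(C)(C)C)c(OC)c2)[C@@H]2[C@](C)(CC[C@@]2(O)C(C)C)CC1=O)C(C)C | intermediate
28 | trans-fused 4β-hydroxy-4α-isopropyl-1β-methyl-8-methylene-9-oxobicyclo[5.3.0]dec-6α-yl 4-(tert-butyldimethylsilyloxy)-3-methoxybenzoate | C=C1C[C@H](OC(=O)c2ccc(O[Si](C)(C)C(C)(C)C)c(OC)c2)[C@@H]2[C@](C)(CC[C@@]2(O)C(C)C)CC1=O | intermediate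
29 | trans-fused 4β,9α-dihydroxy-4α-isopropyl-1β-methyl-8-methylenebicyclo[5.3.0]dec-6α-yl 4-(tert-butyldimethylsilyloxy)-3-methoxybenzoate | C=C1C[C@H](OC(=O)c2ccc(O[Si](C)(C)C(C)(C)C)c(OC)c2)[C@@H]2[C@](C)(CC[C@@]2(O)C(C)C)C[C@@H]1O | intermediate
30 | (1R,4R,5S,6S,9S)-4,9-dihydroxy-4-isopropyl-1-methyl-8-methylenebicyclo[5.3.0]dec-6-yl 4-hydroxy-3-methoxybenzoate (CNP0330487.1) | C=C1C[C@H](OC(=O)c2ccc(O)c(OC)c2)[C@@H]2[C@](C)(CC[C@@]2(O)C(C)C)C[C@@H]1O | target

## Step count and least certain steps

Total step count: 19. Longest linear sequence: 16 steps (steps 1–5, 8–14 and 16–19, from 1 to 30). Steps 6–7 (allene) and step 15 (acid) are side branches.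

Step 8 (key step). Conjugate addition to the fully substituted β-carbon may be slow. Desilylation of the vinyl cation (propargyl transfer without ring closure) or loss of the C9 silyloxy group through the dienol of 9 could then compete. Facial discrimination may also be low, because the controlling group is 1,3 to the reacting carbon in a flexible seven-membered ring. Fallback (stepwise annulation by conjugate addition and aldol condensation), from 9:
- Copper-catalysed 1,4-addition (CuBr·SMe2, TMSCl, THF, −78 °C) of the Grignard reagent from 2-(2-bromoethyl)-2-isopropyl-1,3-dioxolane, a reaction type that reliably goes trans to a 5-substituent, should give trans-5-(tert-butyldimethylsilyloxy)-3-[2-(2-isopropyl-1,3-dioxolan-2-yl)ethyl]-3-methylcycloheptan-1-one F1.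
- Aqueous HCl in THF removes the ketal and the silyl ether to give 5-hydroxy-3-methyl-3-(4-methyl-3-oxopentyl)cycloheptan-1-one F2.
- NaOMe in MeOH closes ring A by intramolecular aldol condensation of C5 onto the side-chain ketone, and the route is rejoined at 16.

Step 13. This is the weakest stereochemical argument in the route. Protonation of the samarium enolate may occur on the β face, for instance by methanol held on the samarium-bound C4 alkoxide, which would give the cis ring fusion. Base cannot be used to correct it, because the β-hydroxy ketone would dehydrate or undergo retro-aldol cleavage. Fallback (a stereospecific hydride shift in place of enolate protonation), from 18: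
- Silylation (TMSCl, imidazole, CH2Cl2) gives 4β,5β-epoxy-4α-isopropyl-1β-methyl-6β,9β-bis(trimethylsilyloxy)bicyclo[5.3.0]decane F3.
- TiCl4 in CH2Cl2 at −78 °C should trigger a semipinacol rearrangement in which the C6 hydrogen, which is α and antiperiplanar to the β C5–O bond, migrates to C5 with inversion. Acidic work-up then gives trans-fused 4β,9β-dihydroxy-4α-isopropyl-1β-methylbicyclo[5.3.0]decan-6-one F4.
- Dess–Martin oxidation of the C9 alcohol rejoins the route at 20.

Step 10. Hydride delivery may take place on the β face if the angular methyl shields less than expected or if the free C9 hydroxyl guides the borohydride. The directed epoxidation would then put the C4 oxygen on the wrong face. Fallback (inversion instead of facial control), from 16: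
- The reduction product in that case is 4-isopropyl-1β-methylbicyclo[5.3.0]dec-4-ene-6α,9β-diol F5.
- Mitsunobu esterification of both carbinols (PPh3, DIAD, 4-nitrobenzoic acid) gives 4-isopropyl-1β-methylbicyclo[5.3.0]dec-4-ene-6β,9α-diyl bis(4-nitrobenzoate) F6.
- Methanolysis (K2CO3, MeOH) gives 4-isopropyl-1β-methylbicyclo[5.3.0]dec-4-ene-6β,9α-diol F7.
- Epoxidation as in step 11 gives 4β,5β-epoxy-4α-isopropyl-1β-methylbicyclo[5.3.0]decane-6β,9α-diol F8, and oxidation as in step 12 returns to 19, where the C9 configuration no longer exists.

Step 17. Condensation at C10 as well as C8, a second condensation, or acid-induced migration of the new alkene into the ring may erode the yield, since the reaction runs under equilibrating acidic conditions at reflux. Fallback (regiodefined enol ether and a preformed iminium salt), from 25: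
- TMSOTf and Et3N give the 9-(trimethylsilyloxy)-8-ene silyl enol ether of 25 with the C4 hydroxyl also silylated F9.
- Eschenmoser's salt (CH2=NMe2+ I−) and a mildly acidic work-up give the 8-[(dimethylamino)methyl] ketone F10.
- MeI gives its trimethylammonium iodide F11, and NaHCO3 eliminates trimethylamine to return to 28.

Step 18. The substrate may oppose the catalyst: approach to the β face of C9 passes the angular methyl, which is 1,3 to the carbonyl carbon, so catalyst control may be incomplete and the 9β-alcohol may form. Fallback (inversion at C9), from 28: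
- Substrate-controlled reduction (NaBH4, CeCl3·7H2O, MeOH) should give the 9β-epimer of 29 F12.
- Mitsunobu reaction with chloroacetic acid (PPh3, DIAD) gives the 9α-chloroacetate of 29 F13.
- K2CO3 in MeOH at 0 °C removes the chloroacetate and the aryl silyl ether together and comes back to the route at 30.

## Further compounds

F1 | step 8 | trans-5-(tert-butyldimethylsilyloxy)-3-[2-(2-isopropyl-1,3-dioxolan-2-yl)ethyl]-3-methylcycloheptan-1-one | O=C1C[C@](C)(CCC2(C(C)C)OCCO2)C[C@@H](O[Si](C)(C)C(C)(C)C)CC1
F2 | step 8 | 5-hydroxy-3-methyl-3-(4-methyl-3-oxopentyl)cycloheptan-1-one (same configuration as F1) | O=C1C[C@](C)(CCC(=O)C(C)C)C[C@@H](O)CC1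
F3 | step 13 | 4β,5β-epoxy-4α-isopropyl-1β-methyl-6β,9β-bis(trimethylsilyloxy)bicyclo[5.3.0]decane | C1C[C@@H](O[Si](C)(C)C)[C@@]23O[C@@]3(C(C)C)CC[C@]2(C)C[C@H]1O[Si](C)(C)C
F4 | step 13 | trans-fused 4β,9β-dihydroxy-4α-isopropyl-1β-methylbicyclo[5.3.0]decan-6-one (5α-H) | O[C@H]1CCC(=O)[C@@H]2[C@](C)(CC[C@@]2(O)C(C)C)C1
F5 | step 10 | 4-isopropyl-1β-methylbicyclo[5.3.0]dec-4-ene-6α,9β-diol | C1C[C@H](O)C2=C(C(C)C)CC[C@]2(C)C[C@H]1O
F6 | step 10 | 4-isopropyl-1β-methylbicyclo[5.3.0]dec-4-ene-6β,9α-diyl bis(4-nitrobenzoate) | C1C[C@@H](OC(=O)c3ccc(cc3)[N+](=O)[O-])C2=C(C(C)C)CC[C@]2(C)C[C@@H]1OC(=O)c1ccc(cc1)[N+](=O)[O-]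
F7 | step 10 | 4-isopropyl-1β-methylbicyclo[5.3.0]dec-4-ene-6β,9α-diol | C1C[C@@H](O)C2=C(C(C)C)CC[C@]2(C)C[C@@H]1O
F8 | step 10 | 4β,5β-epoxy-4α-isopropyl-1β-methylbicyclo[5.3.0]decane-6β,9α-diol | C1C[C@@H](O)[C@@]23O[C@@]3(C(C)C)CC[C@]2(C)C[C@@H]1O
F9 | step 17 | 9-(trimethylsilyloxy)-8-ene silyl enol ether of 25 with the C4 hydroxyl as trimethylsilyl ether | C[Si](C)(C)OC1=CC[C@H](OC(=O)c2ccc(O[Si](C)(C)C(C)(C)C)c(OC)c2)[C@@H]2[C@](C)(CC[C@@]2(O[Si](C)(C)C)C(C)C)C1
F10 | step 17 | 8-[(dimethylamino)methyl] derivative of 25 (both C8 epimers) | CN(C)CC1C[C@H](OC(=O)c2ccc(O[Si](C)(C)C(C)(C)C)c(OC)c2)[C@@H]2[C@](C)(CC[C@@]2(O)C(C)C)CC1=O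
F11 | step 17 | trimethylammonium iodide of F10 (both C8 epimers) | C[N+](C)(C)CC1C[C@H](OC(=O)c2ccc(O[Si](C)(C)C(C)(C)C)c(OC)c2)[C@@H]2[C@](C)(CC[C@@]2(O)C(C)C)CC1=O.[I-]
F12 | step 18 | 9β-epimer of 29 | C=C1C[C@H](OC(=O)c2ccc(O[Si](C)(C)C(C)(C)C)c(OC)c2)[C@@H]2[C@](C)(CC[C@@]2(O)C(C)C)C[C@H]1O
F13 | step 18 | 9α-chloroacetate of 29 | C=C1C[C@H](OC(=O)c2ccc(O[Si](C)(C)C(C)(C)C)c(OC)c2)[C@@H]2[C@](C)(CC[C@@]2(O)C(C)C)C[C@@H]1OC(=O)CCl
A1 | alternative 1 | (2E,6E)-farnesyl diphosphate | CC(C)=CCC/C(C)=C/CC/C(C)=C/COP(=O)(O)OP(=O)(O)O
A2 | alternative 1 | dauca-4,8-diene (daucene) with C1 as in the target | CC1=CC[C@@]2(C)CCC(C(C)C)=C2CC1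
A3 | alternative 2 | tert-butyl{[1-(7-methyl-1,4-dioxaspiro[4.4]non-6-en-6-yl)ethenyl]oxy}dimethylsilane | C=C(O[Si](C)(C)C(C)(C)C)C1=C(C)CCC12OCCO2
A4 | alternative 2 | methyl 3-(tert-butyldimethylsilyloxy)-2-diazobut-3-enoate | COC(=O)C(=[N+]=[N-])C(=C)O[Si](C)(C)C(C)(C)C
A5 | alternative 2 | bicyclic bis(silyl enol ether) with C8 methyl ester, C1 quaternary centre and C4 ketal | COC(=O)C1=C(O[Si](C)(C)C(C)(C)C)C[C@@]2(C)CCC3(OCCO3)C2=C(O[Si](C)(C)C(C)(C)C)C1
A6 | alternative 3 | (E)-4-isopropyl-1-methyl-4-(triethylsilyloxy)cyclodec-1(10)-ene-6,9-dione (daucane locants) | C/C1=C\C(=O)CCC(=O)C[C@](O[Si](CC)(CC)CC)(C(C)C)CC1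
A7 | alternative 3 | trans-fused 4β-(triethylsilyloxy)-4α-isopropyl-1β-methylbicyclo[5.3.0]decane-6,9-dione | O=C1CCC(=O)[C@@H]2[C@](C)(CC[C@@]2(O[Si](CC)(CC)CC)C(C)C)C1
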